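The dihydropyranone ring (O1', C2'–C6') is built by a formal [3+3] annulation across C3'–C4' and O1'–C6'. It is read as (S)-propylene oxide, which supplies O1', the C2' stereocentre and C3'H2, plus a β-lithiated β-methoxyacrylate, whose lithiated carbon is a masked C4' acyl anion and whose ester is C6'. One operation opens the epoxide and lactonises, giving a methoxy lactone; acetylide addition and acid then transpose the carbonyls. The resulting pyranonylacetate is condensed with a quinone methide made from (2R,3R)-2,3-epoxybutane, and the coumarin forms as the isochroman ring opens to free the side-chain alcohol.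

Key step: step 6

Remark on the chemistry: primed locants refer to the dihydropyranone ring (O1', C2' bearing CH3, C3'H2, C4'=O, C5'H, C6' bonded to coumarin C3). Compound 8 is written as the quinone methide; in wet solvents it equilibrates with its lactol (hydrate), and both forms should react alike in step 8.

Step 1
Reactants: 1 1-bromo-3,5-dimethoxybenzene; 2 (2R,3R)-2,3-epoxybutane
Product: 4 (2R,3R)-3-(3,5-dimethoxyphenyl)butan-2-ol, via aryl Grignard reagent 3 (not isolated)
Conditions: Mg, THF, 40 °C; then CuI (10 mol %), 2, THF, −30 °C → rt; 1 M HCl work-up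
Reagents that add atoms: none
Why: Copper-catalysed SN2 opening of the C2-symmetric trans-epoxide by the aryl Grignard reagent (both epoxide carbons are equivalent) should invert the attacked carbon and leave the carbinol carbon untouched, which gives the erythro (2R,3R) array of the target side chain.

Step 2
Reactants: 4 (2R,3R)-3-(3,5-dimethoxyphenyl)butan-2-ol
Product: 5 (1RS,3R,4R)-1,6,8-trimethoxy-3,4-dimethylisochromane
Conditions: HC(OCH3)3 (3 equiv), camphorsulfonic acid (10 mol %), CH2Cl2, 0 °C → rt
Reagents that add atoms: trimethyl orthoformate, COC(OC)OC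
Why: Oxa-Pictet–Spengler cyclisation: the secondary alcohol exchanges onto the orthoformate and the resulting dialkoxycarbenium ion is trapped by the ring carbon ortho to the side chain and para to a methoxy group, the only position that closes a six-membered ring, so C1 enters as an acetal (epimer mixture, erased in step 5) while C3 and C4 are not touched.

Step 3
Reactants: 5 (1RS,3R,4R)-1,6,8-trimethoxy-3,4-dimethylisochromane
Product: 6 (1RS,3R,4R)-5,7-dibromo-1,6,8-trimethoxy-3,4-dimethylisochromane
Conditions: N-bromosuccinimide (2.1 equiv), NaHCO3, MeCN, 0 °C → rt, dark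
Reagents that add atoms: N-bromosuccinimide, BrN1C(=O)CCC1=O
Why: Electrophilic aromatic bromination should take place at C5 and C7, the only free ring positions and both ortho or para to the two methoxy groups, while the bicarbonate buffer keeps the acetal from ionising.

Step 4
Reactants: 6 (1RS,3R,4R)-5,7-dibromo-1,6,8-trimethoxy-3,4-dimethylisochromane
Product: 7 (1RS,3R,4R)-1,6,8-trimethoxy-3,4,5,7-tetramethylisochromane
Conditions: (CH3BO)3 (1.5 equiv), Pd(OAc)2 (5 mol %), 2-dicyclohexylphosphino-2',6'-dimethoxybiphenyl (10 mol %), K3PO4, toluene/H2O, 100 °C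
Reagents that add atoms: trimethylboroxine, CB1OB(C)OB(C)O1
Why: Twofold Suzuki–Miyaura methylation, for which the bulky biaryl phosphine is chosen because both bromides are flanked by two ortho substituents; the acetal and the stereocentres are inert to the basic medium.

Step 5
Reactants: 7 (1RS,3R,4R)-1,6,8-trimethoxy-3,4,5,7-tetramethylisochromane
Product: 8 (3R,4R)-8-hydroxy-3,4,5,7-tetramethyl-3,4-dihydro-6H-isochromen-6-one
Conditions: BBr3 (4 equiv), CH2Cl2, −78 → 0 °C; aq. NaHCO3 work-up
Reagents that add atoms: none
Why: Lewis-acid ether cleavage: BBr3 ionises the acetal to a 2-benzopyrylium ion, whose cationic ring oxygen no longer binds boron, cleaves both aryl methyl ethers by bromide attack on methyl, and on work-up the 6-hydroxy cation loses a proton to give the neutral quinone methide with C3 and C4 unchanged.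

Step 6
Reactants: 9 methyl (2E)-3-methoxyprop-2-enoate; 10 (S)-2-methyloxirane
Product: 13 (6S)-4-methoxy-6-methyl-5,6-dihydro-2H-pyran-2-one, via lithiated methoxyacrylate 11 (not isolated), via lithium alkoxide 12 (not isolated)
Conditions: LiN(iPr)2 (1.05 equiv), THF, −95 °C; BF3·OEt2 (1.1 equiv) then 10 (1.2 equiv), −95 → −78 °C; warm to rt; aq. NH4Cl work-up
Reagents that add atoms: none
Why: LiN(iPr)2 removes the vinylic hydrogen at the methoxy-bearing carbon of 9, which lies cis to the ester, giving an α-methoxyvinyllithium held by chelation to the ester carbonyl; this carbon is an acyl-anion equivalent for C4'. Under BF3 activation it opens (S)-propylene oxide by SN2 attack at the unsubstituted CH2 (C3'–C4' bond), and because the vinyl carbanion reacts with retention the new chain stays cis to the ester, so the δ-alkoxide closes onto the ester carbonyl (O1'–C6' bond) with loss of methoxide. The closest known reaction types are the annulation of β-lithiated β-alkoxyacrylates with aldehydes to give methyl tetronates and the BF3-promoted opening of terminal epoxides by alkenyl- and alkynyllithium reagents. The one ring that closes does so by 6-exo-trig attack of the alkoxide on the ester carbonyl. No stereocentre is created: C2' is carried over unchanged from the epoxide because the C–O bond at the stereocentre is never broken. The step needs β- over α-lithiation (secured by the ester chelate and −95 °C), attack at the terminal epoxide carbon (secured by the steric bias of the SN2 opening at low temperature) and closure without E/Z leakage (secured by the configurational stability of the chelated vinyllithium).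

Step 7
Reactants: 13 (6S)-4-methoxy-6-methyl-5,6-dihydro-2H-pyran-2-one
Product: 15 ethyl 2-[(2S)-2-methyl-4-oxo-3,4-dihydro-2H-pyran-6-yl]acetate, via lithium lactolate 14 (not isolated)
Conditions: HC≡COEt (1.3 equiv), n-BuLi (1.25 equiv), THF, −78 °C; then 13, −78 °C; then 2 M HCl, THF, rt
Reagents that add atoms: ethoxyacetylene, C#COCC; water, O
Why: 1,2-Addition of lithium ethoxyacetylide to the lactone carbonyl keeps the O1'–C6' bond in a lithium lactolate, and aqueous acid then ionises the lactol to a 4-methoxypyrylium-type cation, hydrates the ynol ether to the ethyl ester and hydrolyses the enol ether, a Stork–Danheiser-type 1,3-carbonyl transposition that unveils the C4' ketone without touching C2'.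

Step 8
Reactants: 8 (3R,4R)-8-hydroxy-3,4,5,7-tetramethyl-3,4-dihydro-6H-isochromen-6-one; 15 ethyl 2-[(2S)-2-methyl-4-oxo-3,4-dihydro-2H-pyran-6-yl]acetate
Product: 18 7-hydroxy-5-[(2R,3R)-3-hydroxybutan-2-yl]-6,8-dimethyl-3-[(2S)-2-methyl-4-oxo-3,4-dihydro-2H-pyran-6-yl]-2H-chromen-2-one, via isochroman adduct 16 (not isolated), via ring-opened alkylidene ester 17 (not isolated)
Conditions: Et3N (1.5 equiv), EtOH, 50 °C
Reagents that add atoms: none
Why: Knoevenagel-type cascade: the dienolate of 15 adds through its ester α-carbon to C1 of the quinone methide (1,6-addition), phenoxide-assisted E1cB opening of the isochroman gives the alkylidene ester and frees the secondary alcohol, and the ortho phenol lactonises onto the ethyl ester to give the coumarin, with all three stereocentres spectators.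

Compound list
1 | 1-bromo-3,5-dimethoxybenzene | COc1cc(Br)cc(OC)c1 | starting material
2 | (2R,3R)-2,3-epoxybutane | C[C@H]1O[C@@H]1C | starting material
3 | (3,5-dimethoxyphenyl)magnesium bromide | COc1cc([Mg]Br)cc(OC)c1 | intermediate
4 | (2R,3R)-3-(3,5-dimethoxyphenyl)butan-2-ol | COc1cc(OC)cc(c1)[C@@H](C)[C@@H](C)O | intermediate
5 | (1RS,3R,4R)-1,6,8-trimethoxy-3,4-dimethylisochromane (C1 epimers) | COC1O[C@H](C)[C@H](C)c2cc(OC)cc(OC)c12 | intermediate
6 | (1RS,3R,4R)-5,7-dibromo-1,6,8-trimethoxy-3,4-dimethylisochromane | COC1O[C@H](C)[C@H](C)c2c(Br)c(OC)c(Br)c(OC)c12 | intermediate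
7 | (1RS,3R,4R)-1,6,8-trimethoxy-3,4,5,7-tetramethylisochromane | COC1O[C@H](C)[C@H](C)c2c(C)c(OC)c(C)c(OC)c12 | intermediate
8 | (3R,4R)-8-hydroxy-3,4,5,7-tetramethyl-3,4-dihydro-6H-isochromen-6-one (quinone methide, O2–C1H=C8a, C6=O) | C[C@H]1OC=C2C(O)=C(C)C(=O)C(C)=C2[C@H]1C | intermediate
9 | methyl (2E)-3-methoxyprop-2-enoate | CO/C=C/C(=O)OC | starting material
10 | (S)-2-methyloxirane ((S)-propylene oxide) | C[C@H]1CO1 | starting material
11 | methyl (2E)-3-lithio-3-methoxyprop-2-enoate (lithium cis to the ester) | CO/C([Li])=C/C(=O)OC | intermediate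
12 | lithium alkoxide of methyl (2E,5S)-5-hydroxy-3-methoxyhex-2-enoate | C[C@H](O[Li])C/C(OC)=C\C(=O)OC | intermediate
13 | (6S)-4-methoxy-6-methyl-5,6-dihydro-2H-pyran-2-one | C[C@H]1CC(OC)=CC(=O)O1 | intermediate
14 | lithium (2RS,6S)-2-(ethoxyethynyl)-4-methoxy-6-methyl-5,6-dihydro-2H-pyran-2-olate | CCOC#CC1(O[Li])C=C(OC)C[C@H](C)O1 | intermediate
15 | ethyl 2-[(2S)-2-methyl-4-oxo-3,4-dihydro-2H-pyran-6-yl]acetate | CCOC(=O)CC1=CC(=O)C[C@H](C)O1 | intermediate
16 | ethyl 2-[(3R,4R)-6,8-dihydroxy-3,4,5,7-tetramethylisochroman-1-yl]-2-[(2S)-2-methyl-4-oxo-3,4-dihydro-2H-pyran-6-yl]acetate (mixture at C1 and the α-carbon) | CCOC(=O)C(C1O[C@H](C)[C@H](C)c2c(C)c(O)c(C)c(O)c12)C3=CC(=O)C[C@H](C)O3 | intermediate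
17 | ethyl (2Z)-3-{2,4-dihydroxy-6-[(2R,3R)-3-hydroxybutan-2-yl]-3,5-dimethylphenyl}-2-[(2S)-2-methyl-4-oxo-3,4-dihydro-2H-pyran-6-yl]prop-2-enoate | CCOC(=O)/C(=C\c1c(O)c(C)c(O)c(C)c1[C@@H](C)[C@@H](C)O)C2=CC(=O)C[C@H](C)O2 | intermediate
18 | 7-hydroxy-5-[(2R,3R)-3-hydroxybutan-2-yl]-6,8-dimethyl-3-[(2S)-2-methyl-4-oxo-3,4-dihydro-2H-pyran-6-yl]-2H-chromen-2-one | Cc1c(O)c(C)c2oc(=O)c(C3=CC(=O)C[C@H](C)O3)cc2c1[C@@H](C)[C@@H](C)O | target

Total step count: 8. Longest linear sequence: 6 steps (steps 1 to 5, then step 8); the pyranone branch (steps 6 and 7) joins in step 8.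

Steps most likely to fail

Step 6. The lithiation may be incomplete or the vinyllithium may condense with itself before it meets the epoxide, the epoxide opening may be sluggish, or the boron-bound alkoxide may fail to close. The fallback sets out from 10 and splits the annulation into an alkynylation and a separate conjugate addition. Methyl propiolate (C#CC(=O)OC) is lithiated with n-BuLi in THF at −90 °C and opens 10 at its CH2 under BF3·OEt2 (Yamaguchi–Hirao alkynylation) to give methyl (5S)-5-hydroxyhex-2-ynoate F1. NaOCH3 in CH3OH at rt should then add methoxide to the ynoate, equilibrate the enol-ether geometry by reversible addition and lactonise the isomer whose chain is cis to the ester, which returns to the route at 13.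

Step 7. The acetylide may deprotonate C3'H2 of the lactone and trigger ring-opening elimination to a dienoate, or it may add to C4' with displacement of methoxide instead of adding to the carbonyl. The fallback sets out from 13 and uses a less basic zinc enolate. The Reformatsky reagent from ethyl bromoacetate (CCOC(=O)CBr) and activated Zn in THF should add to the lactone carbonyl to give the cyclic hemiketal ethyl 2-[(2RS,6S)-2-hydroxy-4-methoxy-6-methyl-5,6-dihydro-2H-pyran-2-yl]acetate F2. Dilute HCl in THF then dehydrates the hemiketal and hydrolyses the enol ether, which returns to the route at 15.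

Step 8. The dienolate may attack through ring carbon C5' instead of the ester α-carbon, the ring-opening and lactonisation may stall at the adduct, or the base may erode C2' by reversible retro-oxa-Michael opening of the pyranone. The fallback sets out from 15 and replaces the base-mediated addition by a vinylogous Mukaiyama addition. Silylation with tBuMe2SiOSO2CF3 and Et3N in CH2Cl2 at 0 °C gives the silyl dienol ether ethyl (2E)-2-[(6S)-4-(tert-butyldimethylsilyloxy)-6-methyl-5,6-dihydro-2H-pyran-2-ylidene]acetate F3. Its γ-carbon should add to C1 of 8 under Me3SiOSO2CF3 (10 mol %) in CH2Cl2 at −78 °C, and aqueous work-up gives the isolated adduct 16. Brief treatment of 16 with DBU in EtOH at rt then opens the isochroman and lactonises, which returns to the route at 18.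

Further compounds
F1 | step 6 | methyl (5S)-5-hydroxyhex-2-ynoate | C[C@H](O)CC#CC(=O)OC
F2 | step 7 | ethyl 2-[(2RS,6S)-2-hydroxy-4-methoxy-6-methyl-5,6-dihydro-2H-pyran-2-yl]acetate | CCOC(=O)CC1(O)C=C(OC)C[C@H](C)O1
F3 | step 8 | ethyl (2E)-2-[(6S)-4-(tert-butyldimethylsilyloxy)-6-methyl-5,6-dihydro-2H-pyran-2-ylidene]acetate | CCOC(=O)/C=C1\C=C(O[Si](C)(C)C(C)(C)C)C[C@H](C)O1
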